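**Plan**

1. Retrosynthesis: the CH2OH carbon (C9) is taken back to the acyl group of an N-acyl bornane-10,2-sultam. Both C–O bonds of the dioxane ring (O4'–C8 and O3'–C7) are then cut together, giving the flavone catechol selgin and an N-sinapoyl sultam. Selgin is cut at O1–C2 of ring C and at the chalcone C=C bond, the sinapoyl imide at C7=C8.
2. Forward: rings A, B and the syringyl ring are bought. Ring C closes by Claisen–Schmidt condensation and I2/DMSO oxidative cyclization. The 1,4-dioxane ring closes last, in a silver-mediated oxidative coupling of the two halves.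
3. Enabling feature: the vicinal oxygens O3' and O4' on ring B (a free catechol before the event) and the 4''-OH para to C7 on the syringyl ring, which makes C7 the terminus of a p-quinone methide once C8 has bonded to O4'. The methoxy groups at C3'' and C5'' shut off C–C coupling on that ring.
4. Stereochemistry: C8 (C2 of the dioxane) comes from the (2S)-sultam on C9 by face control at the sp2 carbon. C7 (C3 of the dioxane) comes from C8 by trans-selective, reversible ring closure. The auxiliary leaves in the reduction that makes the CH2OH group.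
5. Locants: sinapoyl chain C7 (benzylic), C8, C9 (carbonyl); primes for ring B, double primes for the syringyl ring.

Key step: step 9

Remark: the sense of induction in step 9 is assumed to follow the accepted model for non-chelated reactions at C(α) of N-enoyl bornane-10,2-sultams (C(α)-Re with the (2R)-auxiliary, hence C(α)-Si with the (2S)-auxiliary used here); this is recalled from the general model, not derived for this substrate.

**Route**

Step 1
Reactants: 1 2',4',6'-trihydroxyacetophenone
Product: 2 4',6'-bis(benzyloxy)-2'-hydroxyacetophenone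
Conditions: BnBr (2.1 equiv), K2CO3, DMF, rt
Reagents that add atoms: benzyl bromide, BrCc1ccccc1
Why: Williamson ether synthesis: the 4'-OH and one of the two equivalent ortho-OH groups are benzylated, while the last ortho-OH is hydrogen-bonded to the acetyl carbonyl, is the least nucleophilic and stays free for the later closure of ring C.

Step 2
Reactants: 3 3,4-dihydroxy-5-methoxybenzaldehyde
Product: 4 3,4-bis(benzyloxy)-5-methoxybenzaldehyde
Conditions: BnBr (2.3 equiv), K2CO3, DMF, 60 °C
Reagents that add atoms: benzyl bromide, BrCc1ccccc1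
Why: Williamson ether synthesis of both catechol hydroxyls, which shields the catechol from base and from iodine in steps 3 and 4.

Step 3
Reactants: 2 4',6'-bis(benzyloxy)-2'-hydroxyacetophenone; 4 3,4-bis(benzyloxy)-5-methoxybenzaldehyde
Product: 5 (E)-3,4,4',6'-tetrakis(benzyloxy)-2'-hydroxy-5-methoxychalcone
Conditions: KOH (50% aq), EtOH/THF, rt
Reagents that add atoms: none
Why: Claisen–Schmidt condensation (crossed aldol, then E1cB loss of water) between the methyl ketone enolate and the non-enolizable aldehyde, which gives the E-enone as the thermodynamic alkene.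

Step 4
Reactants: 5 (E)-3,4,4',6'-tetrakis(benzyloxy)-2'-hydroxy-5-methoxychalcone
Product: 7 5,7,3',4'-tetrakis(benzyloxy)-5'-methoxyflavone, via flavanone 6 (not isolated)
Conditions: I2 (10 mol%), DMSO, 130 °C
Reagents that add atoms: none
Why: I2/DMSO oxidative cyclization of a 2'-hydroxychalcone: 6-endo-trig oxa-Michael addition of the phenol gives flavanone 6, iodination at C3 and loss of HI aromatize ring C, and DMSO turns HI back into I2.

Step 5
Reactants: 7 5,7,3',4'-tetrakis(benzyloxy)-5'-methoxyflavone
Product: 8 selgin (5,7,3',4'-tetrahydroxy-5'-methoxyflavone)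
Conditions: H2 (1 atm), Pd/C (10% Pd on carbon), THF/MeOH 1:1, rt
Reagents that add atoms: none
Why: Hydrogenolysis of the four benzyl ethers over Pd/C, in which the C2=C3 bond of the flavone, part of a vinylogous ester, should stay untouched at 1 atm and room temperature.

Step 6
Reactants: 9 (2S)-bornane-10,2-sultam; 10 bromoacetyl bromide
Product: 11 N-(bromoacetyl)-(2S)-bornane-10,2-sultam
Conditions: NaH (1.1 equiv), THF, 0 °C; then 10, -78 to 0 °C
Reagents that add atoms: none
Why: N-acylation of the sodium salt of the sulfonamide, which attacks the acyl bromide far faster than the alkyl bromide at low temperature.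

Step 7
Reactants: 11 N-(bromoacetyl)-(2S)-bornane-10,2-sultam
Product: 13 N-[(triphenylphosphoranylidene)acetyl]-(2S)-bornane-10,2-sultam, via phosphonium bromide 12 (not isolated)
Conditions: PPh3 (1.05 equiv), toluene, rt; then CH2Cl2/aq Na2CO3, 0 °C
Reagents that add atoms: triphenylphosphine, c1ccc(cc1)P(c1ccccc1)c1ccccc1
Why: SN2 displacement of the α-bromide by PPh3 and deprotonation of the acidic CH2 between phosphonium and imide carbonyl give the carbonyl-stabilized ylide, for which aqueous carbonate is base enough.

Step 8
Reactants: 13 N-[(triphenylphosphoranylidene)acetyl]-(2S)-bornane-10,2-sultam; 14 syringaldehyde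
Product: 15 N-[(E)-3-(4-hydroxy-3,5-dimethoxyphenyl)prop-2-enoyl]-(2S)-bornane-10,2-sultam (N-sinapoyl sultam)
Conditions: toluene, 100 °C
Reagents that add atoms: none
Why: Wittig olefination with a stabilized ylide, reversible in its addition step and therefore E-selective, of a kind that tolerates the free para-hydroxyl of hydroxybenzaldehydes.

Step 9
Reactants: 8 selgin; 15 N-sinapoyl-(2S)-bornane-10,2-sultam
Product: 17 N-acyl-(2S)-bornane-10,2-sultam of the trans-(2S,3R)-1,4-benzodioxane-2-carboxylic acid (flavone at C6; OMe at C8; 4-hydroxy-3,5-dimethoxyphenyl at C3), via quinone methide 16 (not isolated)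
Conditions: Ag2CO3 (3 equiv), acetone/toluene 1:1, 55 °C, N2, dark; 15 (1.3 equiv) added over 4 h; chromatography on silica gel
Reagents that add atoms: none
Why: Proposed new method: monovalent silver on Ag2CO3 takes one electron from each phenoxide, the 4'-O radical of 8 (O4' is para to pyranone C2 and flanked by O3'H and the 5'-OMe, so it is the catechol oxygen deprotonated and oxidized first) joins C8 of the sinapoyl radical of 15 to give p-quinone methide 16, and the neighbouring 3'-OH then adds to C7 of 16 with rearomatization of the syringyl ring. The closest known reactions are the Ag2CO3-mediated coupling of flavone and flavanonol catechols with 4-hydroxycinnamyl alcohols or 4-hydroxycinnamate esters, which leads to racemic trans-benzodioxanes, and the oxidative 8–5 dimerization of N-feruloyl bornane-10,2-sultam, in which the auxiliary controls the new bond at C8; auxiliary control of a C8–O bond in a benzodioxane-forming cross-coupling has not been shown. The dioxane ring is closed by the second bond in a 6-exo-trig mode (oxa-1,6-addition to the exocyclic C7=C1'' bond of the quinone methide). C8 is set by the sultam, because the planar C8 reacts in the s-cis, C=O/SO2-anti conformer in which the (2S)-auxiliary should leave the C8 Si face open, so that O4' arrives there and C8 becomes S; C7 is set by C8, because the closure passes a half-chair with aryl and acyl groups both pseudo-equatorial and is reversible through 16 while the 4''-OH is free, so the trans (3R) isomer should be both the kinetic and the thermodynamic product. The step needs cross- rather than homo-coupling, O4'–C8 and O3'–C7 rather than the reverse regiochemistry, and no C–C coupling, and these are secured by slow addition of 15 to the oxidant and the catechol, by the electronic difference between O4' and O3', and by the methoxy groups at C3'' and C5''. Minor stereoisomers of 17 are diastereomers of it, not enantiomers, and can be removed by chromatography or crystallization before the auxiliary is cleaved.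

Step 10
Reactants: 17 N-acyl-(2S)-bornane-10,2-sultam of the trans-(2S,3R)-benzodioxane-2-carboxylic acid
Product: 19 palstatin, via aldehyde 18 (not isolated)
Conditions: NaBH4 (8 equiv), THF/H2O 4:1, 0 °C to rt; then aq NH4Cl/AcOH to pH 5; 9 recovered
Reagents that add atoms: none
Why: Reductive cleavage of an N-acyl sultam by borohydride: the imide-like carbonyl is reduced through the hemiaminal and aldehyde 18 to the primary alcohol with loss of the sultam anion, while the flavone carbonyl, a vinylogous ester that becomes a vinylogous carboxylate once 7-OH is deprotonated, is inert to NaBH4, and no stereocentre is touched (the descriptor at C2 changes from S to R only because the CIP priorities change).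

**Compound list**

1 | 2',4',6'-trihydroxyacetophenone | CC(=O)c1c(O)cc(O)cc1O | starting material
2 | 4',6'-bis(benzyloxy)-2'-hydroxyacetophenone | CC(=O)c1c(O)cc(OCc2ccccc2)cc1OCc1ccccc1 | intermediate
3 | 3,4-dihydroxy-5-methoxybenzaldehyde (5-hydroxyvanillin) | COc1cc(C=O)cc(O)c1O | starting material
4 | 3,4-bis(benzyloxy)-5-methoxybenzaldehyde | COc1cc(C=O)cc(OCc2ccccc2)c1OCc1ccccc1 | intermediate
5 | (E)-1-[2,4-bis(benzyloxy)-6-hydroxyphenyl]-3-[3,4-bis(benzyloxy)-5-methoxyphenyl]prop-2-en-1-one (chalcone) | COc1cc(/C=C/C(=O)c2c(O)cc(OCc3ccccc3)cc2OCc2ccccc2)cc(OCc2ccccc2)c1OCc1ccccc1 | intermediate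
6 | racemic 5,7-bis(benzyloxy)-2-[3,4-bis(benzyloxy)-5-methoxyphenyl]chroman-4-one (flavanone) | COc1cc(C2CC(=O)c3c(OCc4ccccc4)cc(OCc4ccccc4)cc3O2)cc(OCc2ccccc2)c1OCc1ccccc1 | intermediate
7 | 5,7-bis(benzyloxy)-2-[3,4-bis(benzyloxy)-5-methoxyphenyl]-4H-chromen-4-one | COc1cc(-c2cc(=O)c3c(OCc4ccccc4)cc(OCc4ccccc4)cc3o2)cc(OCc2ccccc2)c1OCc1ccccc1 | intermediate
8 | selgin, 2-(3,4-dihydroxy-5-methoxyphenyl)-5,7-dihydroxy-4H-chromen-4-one | COc1cc(-c2cc(=O)c3c(O)cc(O)cc3o2)cc(O)c1O | intermediate
9 | (2S)-bornane-10,2-sultam, (1R)-(+)-2,10-camphorsultam, (3aR,6S,7aS)-8,8-dimethylhexahydro-3H-3a,6-methano-2,1-benzisothiazole 2,2-dioxide | O=S1(=O)C[C@]23CC[C@H](C2(C)C)C[C@@H]3N1 | starting material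
10 | bromoacetyl bromide | BrCC(Br)=O | starting material
11 | N-(bromoacetyl)-(2S)-bornane-10,2-sultam | O=S1(=O)C[C@]23CC[C@H](C2(C)C)C[C@@H]3N1C(=O)CBr | intermediate
12 | [2-oxo-2-((2S)-bornane-10,2-sultam-N-yl)ethyl]triphenylphosphonium bromide | O=S1(=O)C[C@]23CC[C@H](C2(C)C)C[C@@H]3N1C(=O)C[P+](c4ccccc4)(c5ccccc5)c6ccccc6.[Br-] | intermediate
13 | N-[(triphenylphosphoranylidene)acetyl]-(2S)-bornane-10,2-sultam | O=S1(=O)C[C@]23CC[C@H](C2(C)C)C[C@@H]3N1C(=O)C=P(c4ccccc4)(c5ccccc5)c6ccccc6 | intermediate
14 | syringaldehyde (4-hydroxy-3,5-dimethoxybenzaldehyde) | COc1cc(C=O)cc(OC)c1O | starting material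
15 | N-[(E)-3-(4-hydroxy-3,5-dimethoxyphenyl)prop-2-enoyl]-(2S)-bornane-10,2-sultam | O=S1(=O)C[C@]23CC[C@H](C2(C)C)C[C@@H]3N1C(=O)/C=C/c4cc(OC)c(O)c(OC)c4 | intermediate
16 | p-quinone methide: (8S)-aryl ether in which O4' of selgin (3'-OH free) is bonded to C8 of the N-acyl sultam and C7=C1'' is exocyclic to a 3,5-dimethoxy-4-oxocyclohexa-2,5-dienylidene ring | O=S1(=O)C[C@]23CC[C@H](C2(C)C)C[C@@H]3N1C(=O)[C@@H](Oc4c(OC)cc(-c5cc(=O)c6c(O)cc(O)cc6o5)cc4O)C=C7C=C(OC)C(=O)C(OC)=C7 | intermediate
17 | 5,7-dihydroxy-2-[(2S,3R)-3-(4-hydroxy-3,5-dimethoxyphenyl)-8-methoxy-2-{[(2S)-bornane-10,2-sultam-N-yl]carbonyl}-2,3-dihydro-1,4-benzodioxin-6-yl]-4H-chromen-4-one (trans) | O=S1(=O)C[C@]23CC[C@H](C2(C)C)C[C@@H]3N1C(=O)[C@H]4Oc5c(OC)cc(-c6cc(=O)c7c(O)cc(O)cc7o6)cc5O[C@@H]4c8cc(OC)c(O)c(OC)c8 | intermediate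
18 | (2S,3R)-6-(5,7-dihydroxy-4-oxo-4H-chromen-2-yl)-3-(4-hydroxy-3,5-dimethoxyphenyl)-8-methoxy-2,3-dihydro-1,4-benzodioxine-2-carbaldehyde | COc1cc([C@H]2Oc3cc(-c4cc(=O)c5c(O)cc(O)cc5o4)cc(OC)c3O[C@@H]2C=O)cc(OC)c1O | intermediate
19 | palstatin, 5,7-dihydroxy-2-[(2R,3R)-3-(4-hydroxy-3,5-dimethoxyphenyl)-2-(hydroxymethyl)-8-methoxy-2,3-dihydro-1,4-benzodioxin-6-yl]-4H-chromen-4-one (trans) | COc1cc([C@H]2Oc3cc(-c4cc(=O)c5c(O)cc(O)cc5o4)cc(OC)c3O[C@@H]2CO)cc(OC)c1O | target

**Totals**

Total step count: 10.
Longest linear sequence: 6 steps (steps 1, 3, 4, 5, 9, 10).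

**Steps most likely to fail**

Step 9. The failure processes are poor or reversed facial selectivity at C8, 8–8 homo-coupling of 15 in competition with the cross-coupling, and coupling through O3' in place of O4'. The fallback gives up auxiliary control for the known racemic biomimetic coupling followed by separation of enantiomers. It sets out from 8, which is treated with commercially available (E)-sinapyl alcohol F1 and Ag2CO3 in acetone/toluene at 55 °C. The same radical coupling and oxa-1,6-addition, through the racemic quinone methide F2 (not isolated), should give the racemic trans-benzodioxane, that is 19 together with ent-palstatin F3. Preparative chromatography on a chiral stationary phase (cellulose tris(3,5-dimethylphenylcarbamate)) separates 19 from F3, and the route is rejoined at 19. Neither the sultam branch nor the reduction is needed in this case.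

Step 10. The failure processes are base-induced epimerization at C2 or retro-oxa-Michael opening of the dioxane ring next to the imide carbonyl in the alkaline borohydride medium, and hydride attack on the pyranone. The fallback separates cleavage of the auxiliary from the reduction. It sets out from 17, which is hydrolysed with LiOH/H2O2 in THF/H2O at 0 °C (Na2SO3, then HCl in the work-up). The weakly basic and strongly nucleophilic hydroperoxide should cleave the imide to give the carboxylic acid F4 and return 9. F4, which no longer enolizes readily, is reduced with BH3·SMe2 in THF at 0 °C to rt (MeOH quench), a reagent that reduces carboxylic acids in preference to the vinylogous ester of the flavone. The route is rejoined at 19.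

Step 8. The failure process is protonation of the ylide by the acidic phenol of 14, which stalls the olefination. The fallback builds 15 by N-acylation instead of olefination and sets out from 9. Commercially available sinapic acid F5 is acetylated (Ac2O, pyridine) to 4-O-acetylsinapic acid F6. Oxalyl chloride with catalytic DMF in CH2Cl2 converts F6 into 4-O-acetylsinapoyl chloride F7. F7 acylates the sodium salt of 9 (NaH, toluene, 0 °C to rt) to give the N-(4-acetoxy-3,5-dimethoxycinnamoyl) sultam F8. Pyrrolidine (1.1 equiv, THF, 0 °C) then removes the aryl acetate by aminolysis, and the route is rejoined at 15.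

**Further compounds**

F1 | step 9 | (E)-sinapyl alcohol | COc1cc(/C=C/CO)cc(OC)c1O
F2 | step 9 | racemic p-quinone methide from O4'–C8 coupling of selgin with sinapyl alcohol | COC1=CC(=CC(CO)Oc2c(OC)cc(-c3cc(=O)c4c(O)cc(O)cc4o3)cc2O)C=C(OC)C1=O
F3 | step 9 | ent-palstatin, the (2S,3S)-trans enantiomer | COc1cc([C@@H]2Oc3cc(-c4cc(=O)c5c(O)cc(O)cc5o4)cc(OC)c3O[C@H]2CO)cc(OC)c1O
F4 | step 10 | (2S,3R)-6-(5,7-dihydroxy-4-oxo-4H-chromen-2-yl)-3-(4-hydroxy-3,5-dimethoxyphenyl)-8-methoxy-2,3-dihydro-1,4-benzodioxine-2-carboxylic acid | COc1cc([C@H]2Oc3cc(-c4cc(=O)c5c(O)cc(O)cc5o4)cc(OC)c3O[C@@H]2C(=O)O)cc(OC)c1O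
F5 | step 8 | sinapic acid | COc1cc(/C=C/C(=O)O)cc(OC)c1O
F6 | step 8 | 4-O-acetylsinapic acid | COc1cc(/C=C/C(=O)O)cc(OC)c1OC(C)=O
F7 | step 8 | 4-O-acetylsinapoyl chloride | COc1cc(/C=C/C(=O)Cl)cc(OC)c1OC(C)=O
F8 | step 8 | N-[(E)-3-(4-acetoxy-3,5-dimethoxyphenyl)prop-2-enoyl]-(2S)-bornane-10,2-sultam | O=S1(=O)C[C@]23CC[C@H](C2(C)C)C[C@@H]3N1C(=O)/C=C/c4cc(OC)c(OC(C)=O)c(OC)c4
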